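## Retrosynthetic overview
1. The last step is Pd(0) removal of two O‑allyl groups (7‑O and 3'‑O).
2. Ring C (O1–C2 bond) and the C2 stereocentre come from a new catalytic asymmetric reductive cycloetherification of a 1‑(B‑aryl)‑3‑(2‑hydroxy‑A‑aryl)propan‑1‑one, using a chiral counter‑anion and a Hantzsch ester.
3. The C3–C4 bond comes from Claisen–Schmidt condensation of the B‑ring methyl ketone with 4‑allyloxysalicylaldehyde, followed by CuH 1,4‑reduction.
4. The B‑ring ketone comes from 3,4‑dihydroxyacetophenone by two rearrangements, each with only one free ortho site. The 4‑O‑propargyl ether gives the dimethylchromene, and the 3‑O‑reverse‑prenyl ether gives the C‑prenyl group.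
5. Ring order: aromatic rings A and B are purchased, the dimethylpyran ring is formed first (step 2), and flavan ring C is formed last (step 10).

Assumptions:
- CIP analysis of the given SMILES gives (2S), with priorities O > aryl > CH2 > H.
- The facial sense of the new catalyst cannot be predicted. The (R)‑catalyst is written below, and its equally available antipode is used if it delivers the wrong enantiomer.

## Route

**Step 1**
Reactants: 1, 3,4‑dihydroxyacetophenone; 2, 3‑chloro‑3‑methylbut‑1‑yne
Product: 3, 1‑[3‑hydroxy‑4‑(2‑methylbut‑3‑yn‑2‑yloxy)phenyl]ethanone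
Conditions: K2CO3 (1.05 equiv), KI, DMF, 60 °C, Ar
Reagents that add atoms: 3‑chloro‑3‑methylbut‑1‑yne, C#CC(C)(C)Cl
Why: Williamson‑type O‑propargylation; the 4‑OH para to the acetyl group is clearly the more acidic, so one equivalent of base gives and alkylates the 4‑phenoxide selectively.

**Step 2**
Reactants: 3
Product: 4, 1‑(8‑hydroxy‑2,2‑dimethyl‑2H‑chromen‑6‑yl)ethanone
Conditions: PhNEt2, 190 °C, 2 h
Reagents that add atoms: none
Why: Aryl propargyl ether Claisen rearrangement, then [1,5]‑H shift and oxa‑6π electrocyclisation; the only free ortho carbon is C5 of the acetophenone, so the chromene regiochemistry is forced.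

**Step 3**
Reactants: 5, 2‑methylbut‑3‑en‑2‑ol; 6, di‑tert‑butyl dicarbonate
Product: 7, tert‑butyl (2‑methylbut‑3‑en‑2‑yl) carbonate
Conditions: n‑BuLi, THF, −78 → 0 °C; then Boc2O
Reagents that add atoms: Boc2O, CC(C)(C)OC(=O)OC(=O)OC(C)(C)C
Why: Simple acylation of a lithium tertiary alkoxide to give the mixed carbonate.

**Step 4**
Reactants: 4; 7
Product: 8, 1‑[2,2‑dimethyl‑8‑(2‑methylbut‑3‑en‑2‑yloxy)‑2H‑chromen‑6‑yl]ethanone
Conditions: Pd(PPh3)4 (3 mol%), THF, 0 °C, 1–2 h
Reagents that add atoms: carbonate 7, C=CC(C)(C)OC(=O)OC(C)(C)C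
Why: Decarboxylative Tsuji–Trost O‑allylation; at low temperature the phenoxide attacks the more substituted terminus of the 1,1‑dimethyl‑π‑allyl‑Pd to give the tertiary (reverse‑prenyl) ether.

**Step 5**
Reactants: 8
Product: 9, 1‑[8‑hydroxy‑2,2‑dimethyl‑7‑(3‑methylbut‑2‑en‑1‑yl)‑2H‑chromen‑6‑yl]ethanone
Conditions: PhNEt2, 150 °C, sealed tube, 2 h
Reagents that add atoms: none
Why: Aromatic Claisen [3,3] rearrangement accelerated by the gem‑dimethyl group; C7 is the only ortho C–H (the other ortho carbon carries O1), and allyl inversion turns reverse‑prenyl‑O into C‑prenyl.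

**Step 6**
Reactants: 9; 10, allyl bromide
Product: 11, 1‑[8‑(allyloxy)‑2,2‑dimethyl‑7‑(3‑methylbut‑2‑en‑1‑yl)‑2H‑chromen‑6‑yl]ethanone
Conditions: K2CO3, DMF, 40 °C
Reagents that add atoms: allyl bromide, C=CCBr
Why: Williamson etherification; allyl survives KOH, CuH and Brønsted acid, comes off without acid or H2, and blocks acid cyclisation of the phenol onto the prenyl group.

**Step 7**
Reactants: 12, 2,4‑dihydroxybenzaldehyde; 10
Product: 13, 4‑(allyloxy)‑2‑hydroxybenzaldehyde
Conditions: allyl bromide (1.05 equiv), K2CO3 (1.0 equiv), acetone, reflux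
Reagents that add atoms: allyl bromide, C=CCBr
Why: Regioselective Williamson etherification; the 2‑OH is hydrogen‑bonded to the aldehyde and much less nucleophilic than the 4‑OH.

**Step 8**
Reactants: 11; 13
Product: 14, (E)‑3‑[4‑(allyloxy)‑2‑hydroxyphenyl]‑1‑[8‑(allyloxy)‑2,2‑dimethyl‑7‑prenyl‑2H‑chromen‑6‑yl]prop‑2‑en‑1‑one
Conditions: 50% aq KOH, EtOH, rt, 48 h, dark; AcOH to pH 6 at 0 °C
Reagents that add atoms: none beyond the two reactants (H2O is lost)
Why: Claisen–Schmidt aldol condensation gives the E‑enone; the near‑neutral quench avoids flavylium formation, and the allyl, prenyl and chromene groups are inert to hydroxide.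

**Step 9**
Reactants: 14
Product: 15, 3‑[4‑(allyloxy)‑2‑hydroxyphenyl]‑1‑[8‑(allyloxy)‑2,2‑dimethyl‑7‑prenyl‑2H‑chromen‑6‑yl]propan‑1‑one
Conditions: [(Ph3P)CuH]6 (5 mol%), PhSiH3 (2 equiv), toluene, rt; then NH4F, MeOH–H2O
Reagents that add atoms: none
Why: Stryker‑type CuH conjugate reduction; PPh3‑ligated CuH reduces only the enone, the ketone stays masked as its silyl enol ether, and the fluoride work‑up frees it together with any O‑silylated phenol.

**Step 10 (key new step)**
Reactants: 15
Product: 16, (2S)‑7‑(allyloxy)‑2‑[8‑(allyloxy)‑2,2‑dimethyl‑7‑prenyl‑2H‑chromen‑6‑yl]chromane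
Conditions: (R)‑3,3'‑bis(2,4,6‑triisopropylphenyl)‑H8‑BINOL N‑triflylphosphoramide (5 mol%), di‑tert‑butyl Hantzsch ester (1.5 equiv), 5 Å MS, toluene, 0 → 25 °C, dark
Reagents that add atoms: none (hydride only; H2O is lost)
Why: Proposed new method: catalytic asymmetric reductive cycloetherification, in which keto‑phenol 15 equilibrates with its six‑membered hemiketal, the strong confined chiral acid ionises this (sieves take up the water) to a 2‑aryl‑3,4‑dihydrochromenylium ion held as a contact ion pair with the phosphoramidate, any flav‑2‑ene formed by loss of H‑3 is re‑protonated so all material passes through this one cation, and the same anion hydrogen‑bonds the Hantzsch ester N–H and directs irreversible hydride transfer to the Re face of C2, closing ring C and setting (2S); the free ketone and the four C=C bonds are not reduced by the Hantzsch ester, which is far more nucleophilic toward carbocations than a trisubstituted alkene, so Prins capture by the ortho‑prenyl group should not compete; the closest known reaction types are chiral phosphoric acid/Hantzsch ester transfer hydrogenation of ketimines and quinolines, chiral‑anion‑directed reduction of isobenzopyrylium ions, and racemic Et3SiH/acid reductive cyclisation of such keto‑phenols, and to my knowledge none of these has been shown for non‑aromatic chroman‑2‑yl oxocarbenium ions or for flavan synthesis.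

**Step 11**
Reactants: 16
Product: 17, kazinol B, (2S)‑2‑[8‑hydroxy‑2,2‑dimethyl‑7‑(3‑methylbut‑2‑en‑1‑yl)‑2H‑chromen‑6‑yl]chroman‑7‑ol
Conditions: Pd(PPh3)4 (5 mol%), morpholine (10 equiv), degassed THF, rt
Reagents that add atoms: none
Why: Tsuji–Trost deallylation of aryl allyl ethers under neutral to basic conditions; the C‑prenyl group, the ring‑constrained chromene C–O bond and the benzylic C2–O bond do not ionise, so C2 is not scrambled.

## Compound list
| No. | Name | SMILES | Role |
|---|---|---|---|
| 1 | 3,4‑dihydroxyacetophenone | CC(=O)c1ccc(O)c(O)c1 | starting material |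
| 2 | 3‑chloro‑3‑methylbut‑1‑yne | C#CC(C)(C)Cl | starting material |
| 3 | 1‑[3‑hydroxy‑4‑(2‑methylbut‑3‑yn‑2‑yloxy)phenyl]ethanone | CC(=O)c1ccc(OC(C)(C)C#C)c(O)c1 | intermediate |
| 4 | 1‑(8‑hydroxy‑2,2‑dimethyl‑2H‑chromen‑6‑yl)ethanone | CC(=O)c1cc(O)c2OC(C)(C)C=Cc2c1 | intermediate |
| 5 | 2‑methylbut‑3‑en‑2‑ol | C=CC(C)(C)O | starting material |
| 6 | di‑tert‑butyl dicarbonate | CC(C)(C)OC(=O)OC(=O)OC(C)(C)C | starting material |
| 7 | tert‑butyl (2‑methylbut‑3‑en‑2‑yl) carbonate | C=CC(C)(C)OC(=O)OC(C)(C)C | intermediate |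
| 8 | 1‑[2,2‑dimethyl‑8‑(2‑methylbut‑3‑en‑2‑yloxy)‑2H‑chromen‑6‑yl]ethanone | CC(=O)c1cc(OC(C)(C)C=C)c2OC(C)(C)C=Cc2c1 | intermediate |
| 9 | 1‑[8‑hydroxy‑2,2‑dimethyl‑7‑prenyl‑2H‑chromen‑6‑yl]ethanone | CC(=O)c1cc2C=CC(C)(C)Oc2c(O)c1CC=C(C)C | intermediate |
| 10 | allyl bromide | C=CCBr | starting material |
| 11 | 1‑[8‑(allyloxy)‑2,2‑dimethyl‑7‑prenyl‑2H‑chromen‑6‑yl]ethanone | CC(=O)c1cc2C=CC(C)(C)Oc2c(OCC=C)c1CC=C(C)C | intermediate |
| 12 | 2,4‑dihydroxybenzaldehyde | O=Cc1ccc(O)cc1O | starting material |
| 13 | 4‑(allyloxy)‑2‑hydroxybenzaldehyde | O=Cc1ccc(OCC=C)cc1O | intermediate |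
| 14 | (E)‑2‑hydroxy retro‑chalcone, bis(allyl) ether | O=C(/C=C/c1ccc(OCC=C)cc1O)c1cc2C=CC(C)(C)Oc2c(OCC=C)c1CC=C(C)C | intermediate |
| 15 | saturated keto‑phenol (dihydro‑retro‑chalcone) | O=C(CCc1ccc(OCC=C)cc1O)c1cc2C=CC(C)(C)Oc2c(OCC=C)c1CC=C(C)C | intermediate |
| 16 | (2S)‑7,3'‑di‑O‑allyl kazinol B | CC(C)=CCc1c([C@@H]2CCc3ccc(OCC=C)cc3O2)cc2c(c1OCC=C)OC(C)(C)C=C2 | intermediate |
| 17 | kazinol B, (2S) | CC(C)=CCc1c([C@@H]2CCc3ccc(O)cc3O2)cc2c(c1O)OC(C)(C)C=C2 | target |

## Summary
**Total steps:** 11.
**Longest linear sequence:** 9 (steps 1, 2, 4, 5, 6, 8, 9, 10, 11).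

**Three steps most likely to fail**

1. **Step 10 (new reaction).**
   - Risks: a loose oxocarbenium–anion pair giving low ee; slow ionisation of the hindered hemiketal; Prins or indene formation with the ortho‑prenyl group; acid/hydride reduction of the chromene alkene or of the product's C2–O bond.
   - Fallback (known chemistry, same ketone 15): Noyori–Ikariya transfer hydrogenation with RuCl[(R,R)‑TsDPEN](p‑cymene) in HCO2H/Et3N gives the (R)‑benzylic alcohol and leaves the alkenes alone. Intramolecular Mitsunobu etherification (PPh3, DIAD) then closes the ring with inversion to give (2S)‑16.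

2. **Step 1 (mono‑propargylation of the catechol).**
   - Risks: 3‑O/4‑O mixtures, bis‑ether formation, or base‑induced addition of the free 3‑OH to the alkyne to give a methylene‑benzodioxane.
   - Fallback: differentiate the oxygens with a protecting group instead of relying on acidity. Start from 4‑hydroxy‑3‑methoxyacetophenone, propargylate its single OH, form the chromene thermally, then cleave the methyl ether with sodium ethanethiolate (DMF, 120–130 °C) to reach 4.

3. **Step 5 (Claisen rearrangement into the crowded C7 position).**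
   - Risks: loss of isoprene back to 4, or onward Cope migration to the para carbon.
   - Fallback: O‑allylate 4 and run the parent allyl aryl ether Claisen (PhNEt2, 200 °C) to the 7‑allyl phenol. Then convert allyl to prenyl by cross‑metathesis with 2‑methylbut‑2‑ene (Grubbs II) to give 9; the hindered chromene alkene is expected not to take part.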